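**Strategy.** Ring B is disconnected at C5–C6 and C9–C10: a Diels–Alder reaction between the C6=C7–C8=C9 diene of a geraniol-derived chain and the C5=C10 bond of an acyclic (E)-2-methylenal (C1 = CHO), with ring A still open. The target offers two handles, the C3 oxygen (two carbons from C5) and the vinylic C7–H. A disposable i-Pr2Si bridge from the C3 enol oxygen to C7 makes the cycloaddition a type 2 intramolecular one, forces the quaternary C4 endo, and sets C5, C9 and C10 (trans A/B fusion) in one operation. Fluoride then deletes the bridge, and the liberated C3 methyl ketone closes ring A onto C1 by aldol condensation.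

Key step: step 9

Remark on numbering: labdane numbering is used for all intermediates (C1–C10 ring carbons, C11–C15 side chain, C17 on C8, C18/C19 on C4, C20 on C10).
Remark on the design: without the bridge the enal should add with the formyl group endo and C4 exo, which would give the C9 epimer; the bridge is there to prevent this.
Assumption: the (R)-oxazaborolidinium ion of step 9 is taken to expose the enal face that gives 15 as drawn; if the opposite sense is found, its equally available (S)-enantiomer is used.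

Step 1
Reactants: 1 geraniol
Product: 2 geranyl tert-butyldiphenylsilyl ether
Conditions: t-BuPh2SiCl, imidazole, DMF, 0 °C → rt
Reagents that add atoms: tert-butylchlorodiphenylsilane, CC(C)(C)[Si](Cl)(c1ccccc1)c1ccccc1
Why: Imidazole-promoted silylation of the primary allylic alcohol should give a silyl ether that survives the organolithium, hydride and Lewis-acid steps and leaves together with the bridge in step 10.

Step 2
Reactants: 2 geranyl tert-butyldiphenylsilyl ether
Product: 3 (2E,6E)-8-(tert-butyldiphenylsilyloxy)-2,6-dimethylocta-2,6-dienal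
Conditions: SeO2 (1.1 equiv), 1,4-dioxane–EtOH, 80 °C
Reagents that add atoms: selenium dioxide, O=[Se]=O
Why: Riley allylic oxidation (ene reaction, then [2,3]-sigmatropic shift) should attack the (E)-methyl group of the terminal trisubstituted alkene and give the (E)-enal that fixes the later C8=C9 geometry, the alkene next to the silyl ether being deactivated.

Step 3
Reactants: 3 (2E,6E)-8-(tert-butyldiphenylsilyloxy)-2,6-dimethylocta-2,6-dienal
Product: 4 (3E,7E)-9-(tert-butyldiphenylsilyloxy)-3,7-dimethylnona-3,7-dien-2-ol (racemic at C2 of the chain)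
Conditions: MeMgBr, THF, −78 °C
Reagents that add atoms: methylmagnesium bromide, C[Mg]Br
Why: Grignard 1,2-addition to the enal supplies the carbon that becomes C6; the new carbinol centre is irrelevant because step 4 oxidises it.

Step 4
Reactants: 4 (3E,7E)-9-(tert-butyldiphenylsilyloxy)-3,7-dimethylnona-3,7-dien-2-ol
Product: 5 (3E,7E)-9-(tert-butyldiphenylsilyloxy)-3,7-dimethylnona-3,7-dien-2-one
Conditions: MnO2, CH2Cl2, rt
Reagents that add atoms: none
Why: MnO2 should oxidise the secondary allylic alcohol chemoselectively to the enone without touching the alkene geometry.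

Step 5
Reactants: 5 (3E,7E)-9-(tert-butyldiphenylsilyloxy)-3,7-dimethylnona-3,7-dien-2-one
Product: 6 2,4,6-triisopropylbenzenesulfonylhydrazone of 5
Conditions: 2,4,6-(i-Pr)3C6H2SO2NHNH2, THF–MeOH, rt
Reagents that add atoms: 2,4,6-triisopropylbenzenesulfonyl hydrazide, CC(C)c1cc(C(C)C)c(S(=O)(=O)NN)c(C(C)C)c1
Why: Condensation of the methyl ketone with the arylsulfonyl hydrazide gives the hydrazone needed for the Shapiro reaction, with the methyl group as the only sp3 α-carbon.

Step 6
Reactants: 6 2,4,6-triisopropylbenzenesulfonylhydrazone of 5; 7 methyl 2,2-dimethyl-3-oxobutanoate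
Product: 11 methyl 2,2-dimethyl-3-[(dienyl)diisopropylsilyloxy]but-3-enoate (dienyl = (3E,7E)-9-(tert-butyldiphenylsilyloxy)-3,7-dimethylnona-1,3,7-trien-2-yl), via dienyllithium 8 (not isolated), via chlorosilane 9 (not isolated), via potassium enolate 10 (not isolated)
Conditions: n-BuLi (2.1 equiv), THF, −78 → 0 °C; i-Pr2SiCl2 (3 equiv), −78 °C → rt, volatiles removed; then 7, KN(SiMe3)2, THF–DMPU, −78 °C → rt
Reagents that add atoms: dichlorodiisopropylsilane, CC(C)[Si](Cl)(Cl)C(C)C; n-butyllithium, CCCC[Li] (lithium of 8 only); potassium bis(trimethylsilyl)amide, C[Si](C)(C)[N-][Si](C)(C)C.[K+] (potassium of 10 only)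
Why: The Shapiro reaction (dianion at the methyl group, loss of sulfinate and N2) should give the 2-lithio-1,3-diene 8, which displaces one chloride of excess i-Pr2SiCl2, and the remaining Si–Cl bond then O-silylates the potassium enolate of 7, whose only enolisable position is the acetyl methyl group.

Step 7
Reactants: 11 silyl enol ether ester
Product: 12 2,2-dimethyl-3-[(dienyl)diisopropylsilyloxy]but-3-enal
Conditions: i-Bu2AlH (1.1 equiv), CH2Cl2, −78 °C; aq. potassium sodium tartrate
Reagents that add atoms: none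
Why: Partial reduction of the α-quaternary methyl ester with i-Bu2AlH should stop at the tetrahedral aluminate at −78 °C and release the aldehyde on work-up, the hindered silyl enol ether and the alkenylsilane being inert.

Step 8
Reactants: 12 2,2-dimethyl-3-[(dienyl)diisopropylsilyloxy]but-3-enal; 13 2-(triphenylphosphoranylidene)propanal
Product: 14 (E)-2,4,4-trimethyl-5-[(dienyl)diisopropylsilyloxy]hexa-2,5-dienal (cycloaddition substrate; C1 = CHO, C10=C5 (E), C4 gem-dimethyl, C3 enol ether)
Conditions: benzene, 75 °C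
Reagents that add atoms: none
Why: Wittig olefination with the stabilised formyl ylide should give the (E)-trisubstituted enal (C4 cis to C20, trans to CHO), at a temperature kept below that of the uncatalysed cycloaddition.

Step 9
Reactants: 14 (E)-enal tethered through O–Si(i-Pr)2 to C7 of the diene
Product: 15 bridged cycloadduct: ring B cyclohexene (C5–C10, C7=C8) with CHO and CH3 on C10 and the side chain on C9; C7 and C5 spanned by Si(i-Pr)2–O–C3(=CH2)–C4(CH3)2; C9–H and C5–H cis, both trans to C20; absolute configuration as in the SMILES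
Conditions: (R)-1-(2-methylphenyl)-3,3-diphenyltetrahydro-1H,3H-pyrrolo[1,2-c][1,3,2]oxazaborole (C24H24BNO, 20 mol %), HN(SO2CF3)2 (17 mol %), CH2Cl2 (0.01 M), −40 → 0 °C
Reagents that add atoms: none
Why: The protonated oxazaborolidine binds the formyl group of the (E)-enal, and the tethered 2-silyl-1,3-diene (C6=C7–C8=C9) adds across C5=C10 in a concerted, asynchronous normal-demand [4+2] cycloaddition (type 2 intramolecular Diels–Alder reaction; the closest known types are type 2 cycloadditions on disposable Si–O tethers and oxazaborolidinium-catalysed intramolecular Diels–Alder reactions of 2-substituted enals). Ring B closes by suprafacial [4+2] bonding on both components, and the seven-membered siloxane ring C7–Si–O–C3–C4–C5–C6 closes as the bridging ring of a bicyclo[4.3.1] skeleton with C7=C8 at the bridgehead. The four-atom tether can reach from C7 only to a C4 that lies endo, so C4 and, through the (E)-enal geometry, C20 are endo while the formyl group is exo; with the (E)-C8=C9 bond this places C11, C20 and C4 on one face of ring B, i.e. C9–H and C5–H cis to each other and trans to C20. The trans relation of C1 and C4 across C10–C5 (later the trans A/B fusion) is fixed by the (E)-enal because ring A is still open. Regiochemistry (C6 to C5, C9 to C10) is secured by the tether, which reaches C5 only through the adjacent terminus C6, and is electronically matched (unsubstituted terminus to the β-carbon). The absolute sense comes from the catalyst, which shields one face of the s-trans enal, and high dilution suppresses intermolecular Mukaiyama-type addition of the enol ether.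

Step 10
Reactants: 15 bridged cycloadduct
Product: 18 15-hydroxy-labda-1,7,13E-trien-3-one (ring A Δ1-3-one, trans-fused), via keto aldehyde 16 (not isolated), via aldol 17 (not isolated)
Conditions: n-Bu4NF (6 equiv), THF–DMF, 70 °C; then KOH, MeOH, rt
Reagents that add atoms: none
Why: Fluoride should cleave the Si–O bond (enol ether to methyl ketone), protodesilylate the alkenylsilane with retention of the C7=C8 position and remove the t-BuPh2Si group, after which the ketone, enolisable only at C2, undergoes intramolecular aldol condensation with the non-enolisable C1 aldehyde (now reachable because C1 and C4 are trans-diequatorial on the relaxed ring B).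

Step 11
Reactants: 18 15-hydroxy-labda-1,7,13E-trien-3-one
Product: 20 2,15-dihydroxy-labda-7,13E-dien-3-one (C2–OH equatorial, trans to C20), via potassium enolate 19 (not isolated)
Conditions: K[(s-Bu)3BH] (2.2 equiv), THF, −78 °C; then 2-(phenylsulfonyl)-3-phenyloxaziridine, −78 → −40 °C; aq. NH4Cl
Reagents that add atoms: 2-(phenylsulfonyl)-3-phenyloxaziridine, O=S(=O)(c1ccccc1)N1OC1c1ccccc1; potassium tri-sec-butylborohydride, CCC(C)[BH-](C(C)CC)C(C)CC.[K+] (potassium of 19 only)
Why: Conjugate reduction by the hindered borohydride (1,2-attack is blocked by the C4 gem-dimethyl group) gives the C2 enolate regiospecifically, and enolate oxidation by the N-sulfonyloxaziridine should occur anti to the axial methyl groups on C4 and C10, giving the equatorial C2–OH, which is also the thermodynamic epimer.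

Step 12
Reactants: 20 2,15-dihydroxy-labda-7,13E-dien-3-one
Product: 21 labda-7,13E-diene-2,3,15-triol (C2–OH equatorial, C3–OH axial, cis)
Conditions: K[(s-Bu)3BH] (3.5 equiv), THF, −78 → 0 °C; aq. NH4Cl
Reagents that add atoms: none
Why: The bulky borohydride should attack C3 along the equatorial trajectory, the mode established for 2-substituted and 4,4-dimethylcyclohexanones, and give the axial C3–OH cis to C2–OH.

Step 13
Reactants: 21 labda-7,13E-diene-2,3,15-triol
Product: 22 CNP0254679.1 (C2 and C15 diacetate, C3–OH free)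
Conditions: Ac2O (2.3 equiv), pyridine, 0 °C → rt
Reagents that add atoms: acetic anhydride, CC(=O)OC(C)=O
Why: Acetylation should discriminate by steric access, the primary allylic C15–OH and the equatorial C2–OH reacting while the axial C3–OH next to the C4 gem-dimethyl group stays free, and acyl migration would also favour the C2 ester.

**Compound list**

1 | geraniol | CC(C)=CCC/C(C)=C/CO | starting material
2 | geranyl tert-butyldiphenylsilyl ether | CC(C)=CCC/C(C)=C/CO[Si](c1ccccc1)(c1ccccc1)C(C)(C)C | intermediate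
3 | (2E,6E)-8-(tert-butyldiphenylsilyloxy)-2,6-dimethylocta-2,6-dienal | O=C/C(C)=C/CC/C(C)=C/CO[Si](c1ccccc1)(c1ccccc1)C(C)(C)C | intermediate
4 | (3E,7E)-9-(tert-butyldiphenylsilyloxy)-3,7-dimethylnona-3,7-dien-2-ol, racemic | CC(O)/C(C)=C/CC/C(C)=C/CO[Si](c1ccccc1)(c1ccccc1)C(C)(C)C | intermediate
5 | (3E,7E)-9-(tert-butyldiphenylsilyloxy)-3,7-dimethylnona-3,7-dien-2-one | CC(=O)/C(C)=C/CC/C(C)=C/CO[Si](c1ccccc1)(c1ccccc1)C(C)(C)C | intermediate
6 | 2,4,6-triisopropylbenzenesulfonylhydrazone of 5 | CC(=NNS(=O)(=O)c1c(C(C)C)cc(C(C)C)cc1C(C)C)/C(C)=C/CC/C(C)=C/CO[Si](c1ccccc1)(c1ccccc1)C(C)(C)C | intermediate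
7 | methyl 2,2-dimethyl-3-oxobutanoate | COC(=O)C(C)(C)C(C)=O | starting material
8 | (3E,7E)-9-(tert-butyldiphenylsilyloxy)-3,7-dimethylnona-1,3,7-trien-2-yllithium | [Li]C(=C)/C(C)=C/CC/C(C)=C/CO[Si](c1ccccc1)(c1ccccc1)C(C)(C)C | intermediate
9 | chloro(dienyl)diisopropylsilane | CC(C)[Si](Cl)(C(C)C)C(=C)/C(C)=C/CC/C(C)=C/CO[Si](c1ccccc1)(c1ccccc1)C(C)(C)C | intermediate
10 | potassium enolate of 7 | COC(=O)C(C)(C)C(=C)[O-].[K+] | intermediate
11 | methyl 2,2-dimethyl-3-[(dienyl)diisopropylsilyloxy]but-3-enoate | COC(=O)C(C)(C)C(=C)O[Si](C(C)C)(C(C)C)C(=C)/C(C)=C/CC/C(C)=C/CO[Si](c1ccccc1)(c1ccccc1)C(C)(C)C | intermediate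
12 | 2,2-dimethyl-3-[(dienyl)diisopropylsilyloxy]but-3-enal | O=CC(C)(C)C(=C)O[Si](C(C)C)(C(C)C)C(=C)/C(C)=C/CC/C(C)=C/CO[Si](c1ccccc1)(c1ccccc1)C(C)(C)C | intermediate
13 | 2-(triphenylphosphoranylidene)propanal | CC(C=O)=P(c1ccccc1)(c1ccccc1)c1ccccc1 | starting material
14 | (E)-2,4,4-trimethyl-5-[(dienyl)diisopropylsilyloxy]hexa-2,5-dienal | O=C/C(C)=C/C(C)(C)C(=C)O[Si](C(C)C)(C(C)C)C(=C)/C(C)=C/CC/C(C)=C/CO[Si](c1ccccc1)(c1ccccc1)C(C)(C)C | intermediate
15 | bridged cycloadduct (siloxane bridge C7–Si–O–C3–C4–C5) | O=C[C@@]1(C)[C@H](CC/C(C)=C/CO[Si](c2ccccc2)(c2ccccc2)C(C)(C)C)C(C)=C2C[C@@H]1C(C)(C)C(=C)O[Si]2(C(C)C)C(C)C | intermediate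
16 | keto aldehyde (ring B with C10–CHO, C5–C(CH3)2–COCH3, free C15–OH) | O=C[C@@]1(C)[C@H](CC/C(C)=C/CO)C(C)=CC[C@@H]1C(C)(C)C(C)=O | intermediate
17 | 1,15-dihydroxy-labda-7,13E-dien-3-one (C1 epimers) | OC/C=C(\C)CC[C@@H]1C(C)=CC[C@@H]2C(C)(C)C(=O)CC(O)[C@@]12C | intermediate
18 | 15-hydroxy-labda-1,7,13E-trien-3-one | OC/C=C(\C)CC[C@@H]1C(C)=CC[C@@H]2C(C)(C)C(=O)C=C[C@@]12C | intermediate
19 | dipotassium C2-enolate/C15-alkoxide of the 3-ketone | [K+].[K+].[O-]C/C=C(\C)CC[C@@H]1C(C)=CC[C@@H]2C(C)(C)C([O-])=CC[C@@]12C | intermediate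
20 | 2,15-dihydroxy-labda-7,13E-dien-3-one | OC/C=C(\C)CC[C@@H]1C(C)=CC[C@@H]2C(C)(C)C(=O)[C@@H](O)C[C@@]12C | intermediate
21 | labda-7,13E-diene-2,3,15-triol | OC/C=C(\C)CC[C@@H]1C(C)=CC[C@@H]2C(C)(C)[C@@H](O)[C@@H](O)C[C@@]12C | intermediate
22 | CNP0254679.1 | CC(=O)OC/C=C(\C)CC[C@@H]1C(C)=CC[C@@H]2C(C)(C)[C@@H](O)[C@@H](OC(C)=O)C[C@@]12C | target

**Step count and risk**

Total steps: 13. Longest linear sequence: 13 (from geraniol; 7 and 13 are purchased).

Most likely to fail:

1. Step 9. What may go wrong: poor enantiofacial discrimination by the catalyst on this hindered, tethered enal, or Lewis-acid-induced consumption of the enol ether. Fallback: absolute control is moved into the tether and the cycloaddition is run thermally. Chlorosilane 9 is quenched (imidazole, DMF) with methyl (R)-3-hydroxy-2,2-dimethylpent-4-enoate F1, itself made from acrolein and 1-methoxy-2-methyl-1-(trimethylsilyloxy)propene by an oxazaborolidinone-promoted Mukaiyama aldol reaction, to give silyl ether ester F2. i-Bu2AlH gives aldehyde F3 and ylide 13 gives enal F4. Heating (toluene, 170 °C) effects the uncatalysed type 2 cycloaddition, the C3 carbinol centre relaying its configuration, and cycloadduct F5 is separated from its diastereomer (the (R)-ester is chosen on the assumption that the vinyl group avoids the diene in the bridged transition state; if the other diastereomer dominates, the enantiomeric ester is used). Ph3P=CH2 converts the aldehyde into vinyl compound F6, n-Bu4NF gives diol F7, and the second-generation Grubbs catalyst RuCl2(=CHPh)(PCy3)(H2IMes) closes ring A to cyclohexenol F8. MnO2 oxidises both allylic alcohols to enone–enal F9, and K[(s-Bu)3BH] (3.3 equiv; 1,2 at the enal, 1,4 at the enone) followed by the oxaziridine returns to the route at 20.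

2. Step 6. What may go wrong: double substitution at silicon, or failure of the hindered chlorosilane to O-silylate the enolate. Fallback: the Si–C7 bond is made by hydrosilylation instead. Aldehyde 3 is converted with lithiated Me3SiCHN2 (Colvin rearrangement) into enyne F10. Keto ester 7 is O-silylated (KN(SiMe3)2, i-Pr2SiHCl) to hydrosilyl enol ether F11. [(C5Me5)Ru(NCMe)3]PF6 then adds the Si–H bond of F11 across the terminal alkyne of F10 with silicon at the internal carbon, returning to the route at 11.

3. Step 10. What may go wrong: the fluoride-mediated protodesilylation stalls at the hindered alkenyl fluorosilane, so the cascade does not reach the enone. Fallback: silicon is removed electrophilically. CF3CO2H in wet CH2Cl2 (0 °C) hydrolyses the enol ether of 15 and ipso-protonates C7 (β-silyl cation at tertiary C8), giving silyl-protected keto aldehyde F12. KOH/MeOH closes ring A to silyl-protected enone F13, and n-Bu4NF at rt frees C15–OH, returning to the route at 18.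

**Further compounds**

F1 | step 9 | methyl (R)-3-hydroxy-2,2-dimethylpent-4-enoate | C=C[C@@H](O)C(C)(C)C(=O)OC
F2 | step 9 | silyl ether ester (C3–O–Si(i-Pr)2–dienyl) | C=C[C@@H](O[Si](C(C)C)(C(C)C)C(=C)/C(C)=C/CC/C(C)=C/CO[Si](c1ccccc1)(c1ccccc1)C(C)(C)C)C(C)(C)C(=O)OC
F3 | step 9 | corresponding aldehyde | C=C[C@@H](O[Si](C(C)C)(C(C)C)C(=C)/C(C)=C/CC/C(C)=C/CO[Si](c1ccccc1)(c1ccccc1)C(C)(C)C)C(C)(C)C=O
F4 | step 9 | corresponding (E)-2-methylenal | C=C[C@@H](O[Si](C(C)C)(C(C)C)C(=C)/C(C)=C/CC/C(C)=C/CO[Si](c1ccccc1)(c1ccccc1)C(C)(C)C)C(C)(C)/C=C(\C)C=O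
F5 | step 9 | bridged cycloadduct with C3 carbinol carbon bearing vinyl | O=C[C@@]1(C)[C@H](CC/C(C)=C/CO[Si](c2ccccc2)(c2ccccc2)C(C)(C)C)C(C)=C2C[C@@H]1C(C)(C)[C@@H](C=C)O[Si]2(C(C)C)C(C)C
F6 | step 9 | C10-vinyl bridged compound | C=C[C@@]1(C)[C@H](CC/C(C)=C/CO[Si](c2ccccc2)(c2ccccc2)C(C)(C)C)C(C)=C2C[C@@H]1C(C)(C)[C@@H](C=C)O[Si]2(C(C)C)C(C)C
F7 | step 9 | desilylated diene diol | C=C[C@@]1(C)[C@H](CC/C(C)=C/CO)C(C)=CC[C@@H]1C(C)(C)[C@H](O)C=C
F8 | step 9 | labda-1,7,13E-triene-3,15-diol (C3 epimeric to the target) | OC/C=C(\C)CC[C@@H]1C(C)=CC[C@@H]2C(C)(C)[C@H](O)C=C[C@@]12C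
F9 | step 9 | 3-oxo-labda-1,7,13E-trien-15-al | O=C/C=C(\C)CC[C@@H]1C(C)=CC[C@@H]2C(C)(C)C(=O)C=C[C@@]12C
F10 | step 6 | (3E,7E)-9-(tert-butyldiphenylsilyloxy)-3,7-dimethylnona-3,7-dien-1-yne | C#C/C(C)=C/CC/C(C)=C/CO[Si](c1ccccc1)(c1ccccc1)C(C)(C)C
F11 | step 6 | methyl 3-(diisopropylsilyloxy)-2,2-dimethylbut-3-enoate | COC(=O)C(C)(C)C(=C)O[SiH](C(C)C)C(C)C
F12 | step 10 | keto aldehyde with t-BuPh2Si ether retained | O=C[C@@]1(C)[C@H](CC/C(C)=C/CO[Si](c2ccccc2)(c2ccccc2)C(C)(C)C)C(C)=CC[C@@H]1C(C)(C)C(C)=O
F13 | step 10 | 15-(tert-butyldiphenylsilyloxy)-labda-1,7,13E-trien-3-one | CC(C)(C)[Si](OC/C=C(\C)CC[C@@H]1C(C)=CC[C@@H]2C(C)(C)C(=O)C=C[C@@]12C)(c1ccccc1)c1ccccc1
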